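**Retrosynthetic overview**
- The two phenols are unmasked last from a 5,7-di-O-methyl flavone. The pyranone ring C is opened to an ortho-hydroxyaryl 1,3-diketone, which comes from Claisen benzoylation of an aryl methyl ketone whose acetyl group is introduced by directed ortho-lithiation.
- The plan rests on one feature of the piperidine (atoms primed): N1' is bonded to C2' (the stereocentre on C6 of ring A) and to C6', the two ends of an otherwise unfunctionalised C2'–C6' chain. N1' is therefore inserted last, between an aryl ketone carbon and a chloride-bearing carbon, by an (R)-selective transaminase with spontaneous ring closure.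
- The ω-chloro ketone comes from 4-hydroxy-2,6-dimethoxybenzaldehyde (para oxygen, the future O1, as its methoxymethyl ether), 4-chlorobutylmagnesium bromide and oxidation.
- Ring order: ring A is bought, the piperidine is closed first (step 4), the pyranone ring C second (step 8), and ring B arrives with benzoyl chloride.

Key step: step 4

Assumption: the target is read as (R) at C2' (N1' > aryl C6 > C3' > H); the para oxygen is carried as a methoxymethyl ether because it is small in the enzyme pocket, directs the later ortho-lithiation and leaves under mild acid, so no Lewis-acid acylation or hydrogenolysis is needed next to the benzylic C–N bond.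

Step 1
Reactants: 1 4-hydroxy-2,6-dimethoxybenzaldehyde; 2 chloromethyl methyl ether
Product: 3 2,6-dimethoxy-4-(methoxymethoxy)benzaldehyde
Conditions: MOMCl, K2CO3, acetone, 0 °C → rt
Reagents that add atoms: chloromethyl methyl ether (2), COCCl
Why: Williamson-type O-alkylation of the acidic para phenol with the reactive α-chloro ether should give the methoxymethyl acetal cleanly, since the phenol is the only nucleophilic site.

Step 2
Reactants: 3 2,6-dimethoxy-4-(methoxymethoxy)benzaldehyde; 4 1-bromo-4-chlorobutane
Product: 6 rac-5-chloro-1-[2,6-dimethoxy-4-(methoxymethoxy)phenyl]pentan-1-ol, via 4-chlorobutylmagnesium bromide 5 (not isolated)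
Conditions: 4, Mg, I2 (cat.), THF, 30 °C; then 3, THF, −20 → 0 °C; aq NH4Cl
Reagents that add atoms: 1-bromo-4-chlorobutane (4), ClCCCCBr
Why: Magnesium inserts into the C–Br bond and leaves the C–Cl bond alone, and the Grignard addition to the aldehyde is faster than any attack on the primary chloride; the carbinol centre is racemic and is erased in step 3.

Step 3
Reactants: 6 rac-5-chloro-1-[2,6-dimethoxy-4-(methoxymethoxy)phenyl]pentan-1-ol
Product: 7 5-chloro-1-[2,6-dimethoxy-4-(methoxymethoxy)phenyl]pentan-1-one
Conditions: Dess–Martin periodinane, pyridine, CH2Cl2, 0 °C → rt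
Reagents that add atoms: none
Why: Dess–Martin oxidation under pyridine buffering should convert the secondary benzylic alcohol into the ketone without acid that could ionise the electron-rich benzylic position or open the acetal.

Step 4
Reactants: 7 5-chloro-1-[2,6-dimethoxy-4-(methoxymethoxy)phenyl]pentan-1-one; 8 isopropylamine
Product: 10 (2R)-2-[2,6-dimethoxy-4-(methoxymethoxy)phenyl]piperidine, via open-chain amino chloride 9 (not isolated)
Conditions: engineered (R)-selective amine transaminase, pyridoxal 5'-phosphate (1 mM), i-PrNH2 (1 M), triethanolamine buffer pH 8.5, DMSO (30% v/v), 40 °C; then NaOH to pH 12, 40 °C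
Reagents that add atoms: isopropylamine (8), CC(C)N
Why: Proposed new method: the pyridoxamine form of the enzyme condenses with the ketone of 7, the active-site lysine shifts a proton through the enzyme-bound quinonoid species onto one face of C2', and hydrolysis releases primary amine 9 while isopropylamine is turned into acetone and recharges the cofactor. The closest known reaction type is the transaminase-triggered cyclisation of unhindered aryl ω-chloro ketones to 2-arylpyrrolidines and 2-arylpiperidines; new here is a ketone twisted by two ortho methoxy groups, for which a variant with a further enlarged large pocket must be found by screening and directed evolution. The piperidine closes by 6-exo-tet SN2 attack of N1' on C6'–Cl, which is irreversible and pulls the unfavourable transamination equilibrium forward, and the final rise in pH completes it. The C2' stereocentre is set by the enzyme alone: with the aryl group in the large pocket and the chlorobutyl chain in the small pocket, an (R)-selective enzyme protonates the face that gives (R). The step needs chemoselectivity for amination over intermolecular displacement of chloride, and the substrate secures it because it has a single carbonyl group, the donor amine is almost fully protonated at pH 8.5, and the primary chloride reacts quickly only with the internal amine; the acetal and methyl ethers are inert at pH 8.5–12.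

Step 5
Reactants: 10 (2R)-2-[2,6-dimethoxy-4-(methoxymethoxy)phenyl]piperidine; 11 formaldehyde
Product: 12 (2R)-2-[2,6-dimethoxy-4-(methoxymethoxy)phenyl]-1-methylpiperidine
Conditions: aq CH2O, NaBH(OAc)3, AcOH (1 equiv), 1,2-dichloroethane, rt
Reagents that add atoms: formaldehyde (11), C=O
Why: Reductive amination of the secondary amine with formaldehyde and NaBH(OAc)3 should methylate nitrogen once, cannot quaternise it, and leaves the non-enolisable C2' centre and the acetal untouched.

Step 6
Reactants: 12 (2R)-2-[2,6-dimethoxy-4-(methoxymethoxy)phenyl]-1-methylpiperidine; 13 N-methoxy-N-methylacetamide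
Product: 15 1-{2,4-dimethoxy-6-(methoxymethoxy)-3-[(2R)-1-methylpiperidin-2-yl]phenyl}ethan-1-one, via aryllithium 14 (not isolated)
Conditions: n-BuLi, THF, 0 °C; then MeC(O)N(OMe)Me, −78 → 0 °C; aq NH4Cl
Reagents that add atoms: N-methoxy-N-methylacetamide (13), CC(=O)N(C)OC
Why: Directed ortho-metalation should take place at the ring C–H flanked by the methoxy and methoxymethoxy groups (the two free ring positions are equivalent), and acylation of the aryllithium with the Weinreb amide stops at the ketone (Weinreb ketone synthesis), with no acid near the benzylic C–N bond.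

Step 7
Reactants: 15 1-{2,4-dimethoxy-6-(methoxymethoxy)-3-[(2R)-1-methylpiperidin-2-yl]phenyl}ethan-1-one; 16 benzoyl chloride
Product: 17 1-{2,4-dimethoxy-6-(methoxymethoxy)-3-[(2R)-1-methylpiperidin-2-yl]phenyl}-3-phenylpropane-1,3-dione
Conditions: LiN(SiMe3)2 (2.5 equiv), THF, −78 °C; then BzCl (1.0 equiv), −78 °C → rt; aq NH4Cl
Reagents that add atoms: benzoyl chloride (16), O=C(Cl)c1ccccc1
Why: Crossed Claisen condensation: deprotonation of the methyl ketone with excess amide base and C-benzoylation should give the 1,3-diketone, which stays deprotonated until the quench and so is not acylated twice.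

Step 8
Reactants: 17 1-{2,4-dimethoxy-6-(methoxymethoxy)-3-[(2R)-1-methylpiperidin-2-yl]phenyl}-3-phenylpropane-1,3-dione
Product: 19 5,7-dimethoxy-6-[(2R)-1-methylpiperidin-2-yl]-2-phenyl-4H-chromen-4-one, via phenol diketone 18 (not isolated)
Conditions: HCl (3 M in MeOH), 55 °C
Reagents that add atoms: none
Why: Acid cleaves the acetal and frees the only phenol ortho to the diketone, which adds to the benzoyl carbonyl and loses water (the cyclodehydration stage of the Baker–Venkataraman flavone synthesis), so ring C can form only towards the oxygen para to the piperidine and the piperidine ends up on C6.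

Step 9
Reactants: 19 5,7-dimethoxy-6-[(2R)-1-methylpiperidin-2-yl]-2-phenyl-4H-chromen-4-one
Product: 20 5,7-dihydroxy-6-[(2R)-1-methylpiperidin-2-yl]-2-phenyl-4H-chromen-4-one
Conditions: BBr3 (6 equiv), CH2Cl2, −78 °C → rt; then H2O, 0 °C
Reagents that add atoms: none
Why: Lewis-acid ether cleavage with BBr3 should remove the 5-methyl group (activated by chelation to the C4 carbonyl) and, with excess reagent, the 7-methyl group, while the low temperature is chosen to avoid opening of the pyranone ring and ionisation at C2'.

**Compound list**
1 | 4-hydroxy-2,6-dimethoxybenzaldehyde | COc1cc(O)cc(OC)c1C=O | starting material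
2 | chloromethyl methyl ether | COCCl | starting material
3 | 2,6-dimethoxy-4-(methoxymethoxy)benzaldehyde | COCOc1cc(OC)c(C=O)c(OC)c1 | intermediate
4 | 1-bromo-4-chlorobutane | ClCCCCBr | starting material
5 | 4-chlorobutylmagnesium bromide | ClCCCC[Mg]Br | intermediate (not isolated)
6 | rac-5-chloro-1-[2,6-dimethoxy-4-(methoxymethoxy)phenyl]pentan-1-ol | OC(CCCCCl)c1c(OC)cc(OCOC)cc1OC | intermediate
7 | 5-chloro-1-[2,6-dimethoxy-4-(methoxymethoxy)phenyl]pentan-1-one | O=C(CCCCCl)c1c(OC)cc(OCOC)cc1OC | intermediate
8 | isopropylamine | CC(C)N | starting material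
9 | (1R)-5-chloro-1-[2,6-dimethoxy-4-(methoxymethoxy)phenyl]pentan-1-amine | N[C@H](CCCCCl)c1c(OC)cc(OCOC)cc1OC | intermediate (not isolated)
10 | (2R)-2-[2,6-dimethoxy-4-(methoxymethoxy)phenyl]piperidine | N1CCCC[C@@H]1c1c(OC)cc(OCOC)cc1OC | intermediate
11 | formaldehyde | C=O | starting material
12 | (2R)-2-[2,6-dimethoxy-4-(methoxymethoxy)phenyl]-1-methylpiperidine | CN1CCCC[C@@H]1c1c(OC)cc(OCOC)cc1OC | intermediate
13 | N-methoxy-N-methylacetamide | CC(=O)N(C)OC | starting material
14 | {2,4-dimethoxy-6-(methoxymethoxy)-3-[(2R)-1-methylpiperidin-2-yl]phenyl}lithium | CN1CCCC[C@@H]1c1c(OC)c([Li])c(OCOC)cc1OC | intermediate (not isolated)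
15 | 1-{2,4-dimethoxy-6-(methoxymethoxy)-3-[(2R)-1-methylpiperidin-2-yl]phenyl}ethan-1-one | CN1CCCC[C@@H]1c1c(OC)c(C(C)=O)c(OCOC)cc1OC | intermediate
16 | benzoyl chloride | O=C(Cl)c1ccccc1 | starting material
17 | 1-{2,4-dimethoxy-6-(methoxymethoxy)-3-[(2R)-1-methylpiperidin-2-yl]phenyl}-3-phenylpropane-1,3-dione | CN1CCCC[C@@H]1c1c(OC)c(C(=O)CC(=O)c2ccccc2)c(OCOC)cc1OC | intermediate
18 | 1-{6-hydroxy-2,4-dimethoxy-3-[(2R)-1-methylpiperidin-2-yl]phenyl}-3-phenylpropane-1,3-dione | CN1CCCC[C@@H]1c1c(OC)c(C(=O)CC(=O)c2ccccc2)c(O)cc1OC | intermediate (not isolated)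
19 | 5,7-dimethoxy-6-[(2R)-1-methylpiperidin-2-yl]-2-phenyl-4H-chromen-4-one | CN1CCCC[C@@H]1c1c(OC)cc2oc(-c3ccccc3)cc(=O)c2c1OC | intermediate
20 | 5,7-dihydroxy-6-[(2R)-1-methylpiperidin-2-yl]-2-phenyl-4H-chromen-4-one | CN1CCCC[C@@H]1c1c(O)cc2oc(-c3ccccc3)cc(=O)c2c1O | target

Total step count: 9. Longest linear sequence: 9 steps (1 → 20).

**Steps most likely to fail**

Step 4. No available variant may accept the twisted, electron-rich ketone, so the amination could stall at low conversion. The aryl group and the chain might also bind in swapped pockets, which would lower or reverse the facial selectivity. Fallback with known auxiliary chemistry, setting out from 7 and returning at 10: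
- Condensation of 7 with 2-methylpropane-2-sulfinamide (in the enantiomer that leads to the 2R piperidine) and Ti(OEt)4 in THF at 70 °C should give the N-tert-butanesulfinyl ketimine F1.
- Reduction with NaBH4 in THF at −50 °C, through the chelated transition state, is expected to give the sulfinamide F2, (R) at C2'. The diastereomers are separable on silica, and LiBH(s-Bu)3 through the open transition state is the alternative if the hindered ketimine reverses the usual sense.
- NaH in THF/DMF should close the ring by N-alkylation to the N-sulfinylpiperidine F3.
- A short treatment with HCl (2 equiv) in MeOH at 0 °C should remove the sulfinyl group faster than the aryl acetal and give 10.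

Step 9. Cleavage of the 7-methyl ether next to the piperidine may be incomplete. Once the ortho phenols are free and nitrogen is protonated or boron-bound, reversible ionisation of the C2'–N1' bond could erode the configuration, and acid-induced opening and reclosure of the pyranone (Wessely–Moser rearrangement) could move the piperidine to C8. Fallback in two stages with a change of mechanism, setting out from 19 and returning at 20:
- BCl3 in CH2Cl2 at −78 → 0 °C should cleave only the carbonyl-chelated 5-methyl ether and give 5-hydroxy-7-methoxy-6-[(2R)-1-methylpiperidin-2-yl]-2-phenyl-4H-chromen-4-one F4.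
- NaSEt in DMF at about 110 °C should then remove the 7-methyl group by SN2 attack of the thiolate on the methyl carbon and give 20. The medium is basic, so N1' stays unprotonated and is a poor leaving group; the enantiomeric purity would still have to be checked.

Step 6. The hindered aryllithium may be quenched by proton transfer from the acetyl group of the amide, or metalation may be incomplete, returning 12. Fallback by halogenation and cross-coupling, setting out from 12 and returning at 15:
- Bromination of the trifluoroacetate salt of 12 with NBS in MeCN at 0 °C should give the aryl bromide (2R)-2-[3-bromo-2,6-dimethoxy-4-(methoxymethoxy)phenyl]-1-methylpiperidine F5; both free ring positions are equivalent and strongly activated, and the nitrogen is protected by protonation.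
- Stille coupling of F5 with tributyl(1-ethoxyvinyl)stannane and Pd(PPh3)4 in toluene at 100 °C should give the enol ether (2R)-2-[3-(1-ethoxyethenyl)-2,6-dimethoxy-4-(methoxymethoxy)phenyl]-1-methylpiperidine F6.
- Brief hydrolysis with dilute aqueous oxalic acid in THF at rt should give 15.

**Further compounds**
F1 | step 4 | N-{5-chloro-1-[2,6-dimethoxy-4-(methoxymethoxy)phenyl]pentylidene}-2-methylpropane-2-sulfinamide (C=N geometry not defined; sulfur in F1–F3 drawn without its configuration) | CC(C)(C)S(=O)N=C(CCCCCl)c1c(OC)cc(OCOC)cc1OC
F2 | step 4 | N-{(1R)-5-chloro-1-[2,6-dimethoxy-4-(methoxymethoxy)phenyl]pentyl}-2-methylpropane-2-sulfinamide | CC(C)(C)S(=O)N[C@H](CCCCCl)c1c(OC)cc(OCOC)cc1OC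
F3 | step 4 | (2R)-1-(tert-butylsulfinyl)-2-[2,6-dimethoxy-4-(methoxymethoxy)phenyl]piperidine | CC(C)(C)S(=O)N1CCCC[C@@H]1c1c(OC)cc(OCOC)cc1OC
F4 | step 9 | 5-hydroxy-7-methoxy-6-[(2R)-1-methylpiperidin-2-yl]-2-phenyl-4H-chromen-4-one | CN1CCCC[C@@H]1c1c(OC)cc2oc(-c3ccccc3)cc(=O)c2c1O
F5 | step 6 | (2R)-2-[3-bromo-2,6-dimethoxy-4-(methoxymethoxy)phenyl]-1-methylpiperidine | CN1CCCC[C@@H]1c1c(OC)c(Br)c(OCOC)cc1OC
F6 | step 6 | (2R)-2-[3-(1-ethoxyethenyl)-2,6-dimethoxy-4-(methoxymethoxy)phenyl]-1-methylpiperidine | CN1CCCC[C@@H]1c1c(OC)c(C(=C)OCC)c(OCOC)cc1OC
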